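**Plan**

- Ring A (C1 CO2H, C2 OMe, C3 side chain, C6 O-aryl) has its two oxygens on C2 and C6, meta to each other and flanking C1. A vinylketene plus alkynyl ether benzannulation produces exactly this pattern, so ring A is assembled from open-chain carbon.
- Retrosynthesis cuts the ring A bonds C1–C2, C5–C6 and C2–C3 (after CO2H → CH2OTBS, OMe → OH, diol → acetonide, ring B hydroxyls → MOM ethers), giving diazoketone 11 and aryl alkynyl ether 23.
- 11 is cut at the enone C=C (Wittig), the diazo carbon (diazo transfer) and the CH2–isopropenyl bond (epoxide opening), back to (R)-benzyl glycidyl ether. 23 is cut at O–C(sp) (trichloroethylene), C(sp)–CH2 (formaldehyde) and the ring B C–OH bond (ortho-lithiation, oxidation), back to 3-hydroxy-5-methylbenzoic acid.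
- Forward: ring B is bought as an arene. Ring A is the only ring built (step 13) and already carries the diaryl ether, the side chain and the future carboxyl carbon. O-methylation, two oxidations and acid deprotection finish the synthesis.
- Stereochemistry: the single stereocentre comes from (R)-benzyl glycidyl ether, is held in the dioxane ring and takes part in no bond-forming step.

Key step: step 13

Remark: at the carbinol carbon the priority order is O > aryl, vinyl, CHO or CH2O > CH2 in every intermediate, so the descriptor stays (R) from 1 to 33.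

**Fragment A: diazoketone 11**

Step 1
Reactants: 1 (2R)-2-[(benzyloxy)methyl]oxirane; 2 isopropenylmagnesium bromide
Product: 3 (2R)-1-(benzyloxy)-4-methylpent-4-en-2-ol
Conditions: CuI (10 mol %), THF, −30 to 0 °C; aq NH4Cl
Reagents that add atoms: none
Why: Copper-catalysed Grignard opening of a terminal epoxide (SN2 at the CH2 terminus) is a standard chain extension; no bond to the stereocentre is broken, so the (R) configuration of 1 is carried into 3.

Step 2
Reactants: 3 (2R)-1-(benzyloxy)-4-methylpent-4-en-2-ol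
Product: 4 (2R)-1-(benzyloxy)-4-methylpentane-2,4-diol
Conditions: Co(acac)2 (cat.), PhSiH3, O2 (1 atm), THF, rt
Reagents that add atoms: dioxygen, O=O
Why: Mukaiyama hydration (cobalt-catalysed hydrogen-atom transfer, capture of the tertiary radical by O2, reduction) adds water in the Markovnikov sense to the 1,1-disubstituted alkene under neutral conditions that leave the benzyl ether and the secondary alcohol alone.

Step 3
Reactants: 4 (2R)-1-(benzyloxy)-4-methylpentane-2,4-diol
Product: 5 (4R)-4-[(benzyloxy)methyl]-2,2,6,6-tetramethyl-1,3-dioxane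
Conditions: 2-methoxypropene, PPTS (cat.), CH2Cl2, 0 °C to rt
Reagents that add atoms: 2-methoxypropene, COC(C)=C
Why: Acid-catalysed ketalisation of a 1,3-diol with an enol ether closes the six-membered acetonide, the irreversible addition to 2-methoxypropene making up for the slow reaction of the tertiary hydroxyl.

Step 4
Reactants: 5 (4R)-4-[(benzyloxy)methyl]-2,2,6,6-tetramethyl-1,3-dioxane
Product: 6 [(4R)-2,2,6,6-tetramethyl-1,3-dioxan-4-yl]methanol
Conditions: H2 (1 atm), Pd/C, EtOAc, rt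
Reagents that add atoms: none
Why: Hydrogenolysis of a benzyl ether over palladium on carbon in a neutral solvent is routine and does not touch the ketal.

Step 5
Reactants: 6 [(4R)-2,2,6,6-tetramethyl-1,3-dioxan-4-yl]methanol; 7 1-(triphenyl-λ5-phosphanylidene)propan-2-one
Product: 9 (3E)-4-[(4R)-2,2,6,6-tetramethyl-1,3-dioxan-4-yl]but-3-en-2-one, via dioxane aldehyde 8 (not isolated)
Conditions: Dess–Martin periodinane, NaHCO3, CH2Cl2, 0 °C to rt; then 7, rt
Reagents that add atoms: none
Why: Dess–Martin oxidation followed in the same flask by a Wittig reaction avoids isolating the epimerisable α-alkoxy aldehyde 8, and the acyl-stabilised ylide should give the (E)-enone.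

Step 6
Reactants: 9 (3E)-4-[(4R)-2,2,6,6-tetramethyl-1,3-dioxan-4-yl]but-3-en-2-one
Product: 11 (3E)-1-diazo-4-[(4R)-2,2,6,6-tetramethyl-1,3-dioxan-4-yl]but-3-en-2-one, via trifluoroacetyl diketone 10 (not isolated)
Conditions: LiN(SiMe3)2, THF, −78 °C; CF3CO2CH2CF3; then MeSO2N3, Et3N, H2O, MeCN, rt
Reagents that add atoms: methanesulfonyl azide, CS(=O)(=O)N=[N+]=[N-]; 2,2,2-trifluoroethyl trifluoroacetate, O=C(OCC(F)(F)F)C(F)(F)F (atoms kept only in 10)
Why: Detrifluoroacetylative diazo transfer: the kinetic enolate at the methyl group undergoes a Claisen condensation with the trifluoroacetate, and the activated diketone 10 accepts the diazo group from the sulfonyl azide with loss of the trifluoroacetyl group, the standard route to α,β-unsaturated diazomethyl ketones.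

**Fragment B: aryl alkynyl ether 23**

Step 7
Reactants: 12 3-hydroxy-5-methylbenzoic acid
Product: 13 3-(hydroxymethyl)-5-methylphenol
Conditions: BH3·THF, THF, 0 °C to rt; MeOH quench
Reagents that add atoms: none
Why: Borane reduces a carboxylic acid to the primary alcohol chemoselectively and tolerates the free phenol.

Step 8
Reactants: 13 3-(hydroxymethyl)-5-methylphenol
Product: 14 1-(methoxymethoxy)-3-[(methoxymethoxy)methyl]-5-methylbenzene
Conditions: NaH (2.4 equiv), MeOCH2Cl (2.4 equiv), DMF, 0 °C to rt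
Reagents that add atoms: chloromethyl methyl ether, COCCl
Why: Williamson-type alkylation of the phenoxide and the alkoxide protects both hydroxyls in one operation and installs the two directing groups for the next step.

Step 9
Reactants: 14 1-(methoxymethoxy)-3-[(methoxymethoxy)methyl]-5-methylbenzene
Product: 17 2-(methoxymethoxy)-6-[(methoxymethoxy)methyl]-4-methylphenol, via aryllithium 15 (not isolated), via arylboronate 16 (not isolated)
Conditions: n-BuLi, TMEDA, Et2O, −78 to 0 °C; B(OMe)3, −78 °C to rt; then H2O2, aq NaOH, 0 °C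
Reagents that add atoms: hydrogen peroxide, OO; n-butyllithium, [Li]CCCC (lithium kept only in 15); trimethyl borate, COB(OC)OC (atoms kept only in 16)
Why: Directed ortho-metalation should occur at the one ring position flanked by both the aryl MOM ether and the benzylic MOM ether (cooperating 1,3-directors), and borylation followed by peroxide oxidation of the C–B bond turns the aryllithium into the phenol.

Step 10
Reactants: 17 2-(methoxymethoxy)-6-[(methoxymethoxy)methyl]-4-methylphenol; 18 trichloroethylene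
Product: 19 2-{[(E)-1,2-dichloroethenyl]oxy}-1-(methoxymethoxy)-3-[(methoxymethoxy)methyl]-5-methylbenzene
Conditions: K2CO3, DMF, 70 °C
Reagents that add atoms: none
Why: Under base trichloroethylene loses HCl to dichloroacetylene, to which the phenoxide adds in anti fashion to give the (E)-1,2-dichlorovinyl ether, an established O-vinylation that makes the hindered aryl–oxygen–carbon link without any aryl coupling.

Step 11
Reactants: 19 2-{[(E)-1,2-dichloroethenyl]oxy}-1-(methoxymethoxy)-3-[(methoxymethoxy)methyl]-5-methylbenzene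
Product: 22 3-{2-(methoxymethoxy)-6-[(methoxymethoxy)methyl]-4-methylphenoxy}prop-2-yn-1-ol, via chloroalkynyl ether 20 (not isolated), via lithium acetylide 21 (not isolated)
Conditions: n-BuLi (2.2 equiv), THF, −78 to −40 °C; then (CH2O)n, −40 °C to rt; aq NaHCO3
Reagents that add atoms: formaldehyde (from paraformaldehyde), C=O; n-butyllithium, [Li]CCCC (lithium kept only in 21)
Why: n-BuLi effects dehydrochlorination to chloroalkyne 20 and then chlorine–lithium exchange to acetylide 21, the standard alkynyl ether synthesis from dichlorovinyl ethers, and the acetylide adds to formaldehyde in a 1,2-addition.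

Step 12
Reactants: 22 3-{2-(methoxymethoxy)-6-[(methoxymethoxy)methyl]-4-methylphenoxy}prop-2-yn-1-ol
Product: 23 tert-butyl[(3-{2-(methoxymethoxy)-6-[(methoxymethoxy)methyl]-4-methylphenoxy}prop-2-yn-1-yl)oxy]dimethylsilane
Conditions: t-BuMe2SiCl, imidazole, CH2Cl2, 0 °C to rt
Reagents that add atoms: tert-butyldimethylsilyl chloride, CC(C)(C)[Si](C)(C)Cl
Why: Silylation of the primary alcohol with imidazole as base is non-acidic and therefore suits the acid-sensitive alkynyl ether.

**Key step and end game**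

Step 13
Reactants: 11 (3E)-1-diazo-4-[(4R)-2,2,6,6-tetramethyl-1,3-dioxan-4-yl]but-3-en-2-one; 23 tert-butyl[(3-{2-(methoxymethoxy)-6-[(methoxymethoxy)methyl]-4-methylphenoxy}prop-2-yn-1-yl)oxy]dimethylsilane
Product: 28 2-({[tert-butyl(dimethyl)silyl]oxy}methyl)-3-{2-(methoxymethoxy)-6-[(methoxymethoxy)methyl]-4-methylphenoxy}-6-[(4R)-2,2,6,6-tetramethyl-1,3-dioxan-4-yl]phenol, via vinylketene 24 (not isolated), via vinylcyclobutenone 25 (not isolated), via dienylketene 26 (not isolated), via cyclohexadienone 27 (not isolated)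
Conditions: hν (medium-pressure Hg lamp, Pyrex filter), ClCH2CH2Cl, rt; then 80 °C
Reagents that add atoms: none
Why: Light converts 11 by Wolff rearrangement into vinylketene 24, whose carbonyl carbon is attacked by the electron-rich alkyne carbon of 23 (the one bearing CH2OTBS) in a [2+2] cycloaddition to give vinylcyclobutenone 25, and warming opens 25 by a reversible 4π electrocyclic reaction to dienylketene 26. Ring A then closes by a 6π electrocyclisation that joins the ketene carbon (future C2) to the terminal alkene carbon (future C3), and cyclohexadienone 27 enolises to phenol 28. The closest known reaction is the Danheiser benzannulation in its diazoketone form, practised with alkoxy- and siloxyalkynes; an aryloxyalkyne is the same kind of oxygen-polarised alkyne. No stereocentre is created, because the sp3 carbons of 25 and 27 end up aromatic, and the dioxane stereocentre is insulated from the reacting π system. The step needs regioselectivity in the [2+2] event, which the oxygen-polarised triple bond supplies, so that the aryloxy group ends up meta to the new hydroxyl with the CH2OTBS carbon between them. As the oxygen substituent is an arene, the thermal retro-ene fragmentation that consumes alkyl alkynyl ethers at this temperature has no hydrogen to transfer.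

Step 14
Reactants: 28 2-({[tert-butyl(dimethyl)silyl]oxy}methyl)-3-{2-(methoxymethoxy)-6-[(methoxymethoxy)methyl]-4-methylphenoxy}-6-[(4R)-2,2,6,6-tetramethyl-1,3-dioxan-4-yl]phenol
Product: 29 tert-butyl[(2-methoxy-6-{2-(methoxymethoxy)-6-[(methoxymethoxy)methyl]-4-methylphenoxy}-3-[(4R)-2,2,6,6-tetramethyl-1,3-dioxan-4-yl]phenyl)methoxy]dimethylsilane
Conditions: MeI, Cs2CO3, DMF, rt
Reagents that add atoms: iodomethane, CI
Why: Williamson O-methylation; the phenoxide, although flanked by two substituents, should still be alkylated readily by the small electrophile in DMF.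

Step 15
Reactants: 29 tert-butyl[(2-methoxy-6-{2-(methoxymethoxy)-6-[(methoxymethoxy)methyl]-4-methylphenoxy}-3-[(4R)-2,2,6,6-tetramethyl-1,3-dioxan-4-yl]phenyl)methoxy]dimethylsilane
Product: 30 (2-methoxy-6-{2-(methoxymethoxy)-6-[(methoxymethoxy)methyl]-4-methylphenoxy}-3-[(4R)-2,2,6,6-tetramethyl-1,3-dioxan-4-yl]phenyl)methanol
Conditions: Bu4NF, THF, 0 °C to rt
Reagents that add atoms: none
Why: Fluoride cleaves the Si–O bond of the primary silyl ether, while MOM ethers and the ketal are inert to Bu4NF.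

Step 16
Reactants: 30 (2-methoxy-6-{2-(methoxymethoxy)-6-[(methoxymethoxy)methyl]-4-methylphenoxy}-3-[(4R)-2,2,6,6-tetramethyl-1,3-dioxan-4-yl]phenyl)methanol
Product: 31 2-methoxy-6-{2-(methoxymethoxy)-6-[(methoxymethoxy)methyl]-4-methylphenoxy}-3-[(4R)-2,2,6,6-tetramethyl-1,3-dioxan-4-yl]benzaldehyde
Conditions: Dess–Martin periodinane, NaHCO3, CH2Cl2, rt
Reagents that add atoms: none
Why: Dess–Martin oxidation takes the hindered benzylic alcohol to the aldehyde without over-oxidation, and the bicarbonate buffer protects the acetals.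

Step 17
Reactants: 31 2-methoxy-6-{2-(methoxymethoxy)-6-[(methoxymethoxy)methyl]-4-methylphenoxy}-3-[(4R)-2,2,6,6-tetramethyl-1,3-dioxan-4-yl]benzaldehyde
Product: 32 2-methoxy-6-{2-(methoxymethoxy)-6-[(methoxymethoxy)methyl]-4-methylphenoxy}-3-[(4R)-2,2,6,6-tetramethyl-1,3-dioxan-4-yl]benzoic acid
Conditions: NaClO2, NaH2PO4, 2-methylbut-2-ene, t-BuOH/H2O, rt
Reagents that add atoms: sodium chlorite, [Na+].[O-]Cl=O
Why: Pinnick oxidation converts even di-ortho-substituted benzaldehydes into acids, and 2-methylbut-2-ene traps the hypochlorous acid that would otherwise chlorinate the electron-rich rings.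

Step 18
Reactants: 32 2-methoxy-6-{2-(methoxymethoxy)-6-[(methoxymethoxy)methyl]-4-methylphenoxy}-3-[(4R)-2,2,6,6-tetramethyl-1,3-dioxan-4-yl]benzoic acid
Product: 33 3-[(1R)-1,3-dihydroxy-3-methylbutyl]-6-[2-hydroxy-6-(hydroxymethyl)-4-methylphenoxy]-2-methoxybenzoic acid
Conditions: HCl (3 M aq), THF, 40 °C
Reagents that add atoms: none
Why: Aqueous acid hydrolyses the two MOM acetals and the acetonide in one operation; no bond to the carbinol carbon is cleaved, and ionisation at this benzylic position is held back by the meta carboxyl group and by the twisted, doubly flanked methoxy group, so the (R) configuration should survive.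

**Compound list**

1 | (2R)-2-[(benzyloxy)methyl]oxirane | O(Cc1ccccc1)C[C@H]1CO1 | starting material
2 | isopropenylmagnesium bromide | CC(=C)[Mg]Br | starting material
3 | (2R)-1-(benzyloxy)-4-methylpent-4-en-2-ol | O(Cc1ccccc1)C[C@H](O)CC(C)=C | intermediate
4 | (2R)-1-(benzyloxy)-4-methylpentane-2,4-diol | O(Cc1ccccc1)C[C@H](O)CC(C)(C)O | intermediate
5 | (4R)-4-[(benzyloxy)methyl]-2,2,6,6-tetramethyl-1,3-dioxane | O(Cc1ccccc1)C[C@H]1CC(C)(C)OC(C)(C)O1 | intermediate
6 | [(4R)-2,2,6,6-tetramethyl-1,3-dioxan-4-yl]methanol | OC[C@H]1CC(C)(C)OC(C)(C)O1 | intermediate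
7 | 1-(triphenyl-λ5-phosphanylidene)propan-2-one | CC(=O)C=P(c1ccccc1)(c1ccccc1)c1ccccc1 | starting material
8 | (4R)-2,2,6,6-tetramethyl-1,3-dioxane-4-carbaldehyde | O=C[C@H]1CC(C)(C)OC(C)(C)O1 | intermediate
9 | (3E)-4-[(4R)-2,2,6,6-tetramethyl-1,3-dioxan-4-yl]but-3-en-2-one | CC(=O)/C=C/[C@H]1CC(C)(C)OC(C)(C)O1 | intermediate
10 | (5E)-1,1,1-trifluoro-6-[(4R)-2,2,6,6-tetramethyl-1,3-dioxan-4-yl]hex-5-ene-2,4-dione | FC(F)(F)C(=O)CC(=O)/C=C/[C@H]1CC(C)(C)OC(C)(C)O1 | intermediate
11 | (3E)-1-diazo-4-[(4R)-2,2,6,6-tetramethyl-1,3-dioxan-4-yl]but-3-en-2-one | [N-]=[N+]=CC(=O)/C=C/[C@H]1CC(C)(C)OC(C)(C)O1 | intermediate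
12 | 3-hydroxy-5-methylbenzoic acid | Cc1cc(O)cc(C(=O)O)c1 | starting material
13 | 3-(hydroxymethyl)-5-methylphenol | Cc1cc(O)cc(CO)c1 | intermediate
14 | 1-(methoxymethoxy)-3-[(methoxymethoxy)methyl]-5-methylbenzene | COCOCc1cc(C)cc(OCOC)c1 | intermediate
15 | {2-(methoxymethoxy)-6-[(methoxymethoxy)methyl]-4-methylphenyl}lithium | COCOCc1cc(C)cc(OCOC)c1[Li] | intermediate
16 | dimethyl {2-(methoxymethoxy)-6-[(methoxymethoxy)methyl]-4-methylphenyl}boronate | COCOCc1cc(C)cc(OCOC)c1B(OC)OC | intermediate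
17 | 2-(methoxymethoxy)-6-[(methoxymethoxy)methyl]-4-methylphenol | COCOCc1cc(C)cc(OCOC)c1O | intermediate
18 | trichloroethylene | ClC=C(Cl)Cl | starting material
19 | 2-{[(E)-1,2-dichloroethenyl]oxy}-1-(methoxymethoxy)-3-[(methoxymethoxy)methyl]-5-methylbenzene | COCOCc1cc(C)cc(OCOC)c1O/C(Cl)=C\Cl | intermediate
20 | 2-[(chloroethynyl)oxy]-1-(methoxymethoxy)-3-[(methoxymethoxy)methyl]-5-methylbenzene | COCOCc1cc(C)cc(OCOC)c1OC#CCl | intermediate
21 | ({2-(methoxymethoxy)-6-[(methoxymethoxy)methyl]-4-methylphenoxy}ethynyl)lithium | COCOCc1cc(C)cc(OCOC)c1OC#C[Li] | intermediate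
22 | 3-{2-(methoxymethoxy)-6-[(methoxymethoxy)methyl]-4-methylphenoxy}prop-2-yn-1-ol | COCOCc1cc(C)cc(OCOC)c1OC#CCO | intermediate
23 | tert-butyl[(3-{2-(methoxymethoxy)-6-[(methoxymethoxy)methyl]-4-methylphenoxy}prop-2-yn-1-yl)oxy]dimethylsilane | COCOCc1cc(C)cc(OCOC)c1OC#CCO[Si](C)(C)C(C)(C)C | intermediate
24 | (3E)-4-[(4R)-2,2,6,6-tetramethyl-1,3-dioxan-4-yl]buta-1,3-dien-1-one | O=C=C/C=C/[C@H]1CC(C)(C)OC(C)(C)O1 | intermediate
25 | 2-({[tert-butyl(dimethyl)silyl]oxy}methyl)-3-{2-(methoxymethoxy)-6-[(methoxymethoxy)methyl]-4-methylphenoxy}-4-{(E)-2-[(4R)-2,2,6,6-tetramethyl-1,3-dioxan-4-yl]ethenyl}cyclobut-2-en-1-one (both C4 epimers) | O=C1C(CO[Si](C)(C)C(C)(C)C)=C(Oc2c(OCOC)cc(C)cc2COCOC)C1/C=C/[C@H]3CC(C)(C)OC(C)(C)O3 | intermediate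
26 | 2-({[tert-butyl(dimethyl)silyl]oxy}methyl)-3-{2-(methoxymethoxy)-6-[(methoxymethoxy)methyl]-4-methylphenoxy}-6-[(4R)-2,2,6,6-tetramethyl-1,3-dioxan-4-yl]hexa-1,3,5-trien-1-one (C2 and C5 cis on the central double bond, 5E) | O=C=C(CO[Si](C)(C)C(C)(C)C)/C(Oc2c(OCOC)cc(C)cc2COCOC)=C\C=C\[C@H]1CC(C)(C)OC(C)(C)O1 | intermediate
27 | 2-({[tert-butyl(dimethyl)silyl]oxy}methyl)-3-{2-(methoxymethoxy)-6-[(methoxymethoxy)methyl]-4-methylphenoxy}-6-[(4R)-2,2,6,6-tetramethyl-1,3-dioxan-4-yl]cyclohexa-2,4-dien-1-one (both C6 epimers) | O=C1C(CO[Si](C)(C)C(C)(C)C)=C(Oc2c(OCOC)cc(C)cc2COCOC)C=CC1[C@H]3CC(C)(C)OC(C)(C)O3 | intermediate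
28 | 2-({[tert-butyl(dimethyl)silyl]oxy}methyl)-3-{2-(methoxymethoxy)-6-[(methoxymethoxy)methyl]-4-methylphenoxy}-6-[(4R)-2,2,6,6-tetramethyl-1,3-dioxan-4-yl]phenol | Oc1c([C@H]2CC(C)(C)OC(C)(C)O2)ccc(Oc2c(OCOC)cc(C)cc2COCOC)c1CO[Si](C)(C)C(C)(C)C | intermediate
29 | tert-butyl[(2-methoxy-6-{2-(methoxymethoxy)-6-[(methoxymethoxy)methyl]-4-methylphenoxy}-3-[(4R)-2,2,6,6-tetramethyl-1,3-dioxan-4-yl]phenyl)methoxy]dimethylsilane | COc1c([C@H]2CC(C)(C)OC(C)(C)O2)ccc(Oc2c(OCOC)cc(C)cc2COCOC)c1CO[Si](C)(C)C(C)(C)C | intermediate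
30 | (2-methoxy-6-{2-(methoxymethoxy)-6-[(methoxymethoxy)methyl]-4-methylphenoxy}-3-[(4R)-2,2,6,6-tetramethyl-1,3-dioxan-4-yl]phenyl)methanol | COc1c([C@H]2CC(C)(C)OC(C)(C)O2)ccc(Oc2c(OCOC)cc(C)cc2COCOC)c1CO | intermediate
31 | 2-methoxy-6-{2-(methoxymethoxy)-6-[(methoxymethoxy)methyl]-4-methylphenoxy}-3-[(4R)-2,2,6,6-tetramethyl-1,3-dioxan-4-yl]benzaldehyde | COc1c([C@H]2CC(C)(C)OC(C)(C)O2)ccc(Oc2c(OCOC)cc(C)cc2COCOC)c1C=O | intermediate
32 | 2-methoxy-6-{2-(methoxymethoxy)-6-[(methoxymethoxy)methyl]-4-methylphenoxy}-3-[(4R)-2,2,6,6-tetramethyl-1,3-dioxan-4-yl]benzoic acid | COc1c([C@H]2CC(C)(C)OC(C)(C)O2)ccc(Oc2c(OCOC)cc(C)cc2COCOC)c1C(=O)O | intermediate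
33 | 3-[(1R)-1,3-dihydroxy-3-methylbutyl]-6-[2-hydroxy-6-(hydroxymethyl)-4-methylphenoxy]-2-methoxybenzoic acid | COc1c([C@H](O)CC(C)(C)O)ccc(Oc2c(O)cc(C)cc2CO)c1C(=O)O | target

**Count and risks**

Total step count: 18. Longest linear sequence: 12 steps (steps 1–6 or 7–12, then 13–18).

Step 13 (benzannulation). The aryloxyalkyne is only moderately electron-rich, so capture of the short-lived vinylketene 24 may be slower than ketene dimerisation, acylation of the product phenol by 24, or photodegradation of 23. The fallback keeps the benzannulation but uses a siloxyalkyne, the proven partner, and forms the diaryl ether afterwards. It sets out from 11 (and from aryllithium 15) and returns to the route at 29.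
- Commercial tert-butyldimethyl(prop-2-ynyloxy)silane is deprotonated with n-BuLi to (3-{[tert-butyl(dimethyl)silyl]oxy}prop-1-yn-1-yl)lithium F1. This is oxidised with lithium tert-butyl peroxide to lithium 3-{[tert-butyl(dimethyl)silyl]oxy}prop-1-yn-1-olate F2 and O-silylated with i-Pr3SiOTf to tert-butyl(dimethyl)[(3-{[tri(propan-2-yl)silyl]oxy}prop-2-yn-1-yl)oxy]silane F3.
- Irradiation of 11 with F3 and heating as in step 13 should lead through 24, the 3-triisopropylsiloxy-4-vinylcyclobutenone F4, the triisopropylsiloxy dienylketene F5 and the triisopropylsiloxy cyclohexadienone F6 to 2-({[tert-butyl(dimethyl)silyl]oxy}methyl)-6-[(4R)-2,2,6,6-tetramethyl-1,3-dioxan-4-yl]-3-{[tri(propan-2-yl)silyl]oxy}phenol F7.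
- Methylation (MeI, K2CO3, acetone) should give tert-butyl[(2-methoxy-3-[(4R)-2,2,6,6-tetramethyl-1,3-dioxan-4-yl]-6-{[tri(propan-2-yl)silyl]oxy}phenyl)methoxy]dimethylsilane F8. Selective cleavage of the aryl O–Si bond (Cs2CO3, wet DMF) should then give 2-({[tert-butyl(dimethyl)silyl]oxy}methyl)-3-methoxy-4-[(4R)-2,2,6,6-tetramethyl-1,3-dioxan-4-yl]phenol F9.
- Aryllithium 15 is quenched with I2 to give 2-iodo-1-(methoxymethoxy)-3-[(methoxymethoxy)methyl]-5-methylbenzene F10. Ullmann-type O-arylation of F9 with F10 (CuI, picolinic acid, K3PO4, DMSO, 90 °C) should deliver 29.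

Step 11 (alkynyl ether formation). Excess n-BuLi may lithiate ortho to a MOM group or at the benzylic CH2, the stabilised aryloxyacetylide may capture formaldehyde incompletely, and the free propargylic alcohol may suffer acid-catalysed hydration of the ynol ether during isolation. The fallback makes the O–C(sp) bond by copper catalysis with the CH2OTBS unit already in place, using no organolithium and no formaldehyde. It sets out from 17 and returns at 23, replacing steps 10–12.
- (tert-Butyldimethylsilyloxy)acetaldehyde is converted by Ramirez olefination (CBr4, PPh3) into tert-butyl[(3,3-dibromoprop-2-en-1-yl)oxy]dimethylsilane F11.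
- Coupling of F11 with 17 (CuI, 2,2'-bipyridine, K3PO4, toluene, 110 °C) should give the bromoenol ether tert-butyl{[(2Z)-3-bromo-3-{2-(methoxymethoxy)-6-[(methoxymethoxy)methyl]-4-methylphenoxy}prop-2-en-1-yl]oxy}dimethylsilane F12.
- Anti dehydrobromination of F12 with KOt-Bu in THF should give 23.

Step 18 (global deprotection). The acid strength needed for the benzylic (alkyl) MOM ether may, once the acetonide has gone, ionise the ring A carbinol and erode its configuration or cause elimination; alternatively the alkyl MOM ether may be cleaved incompletely. The fallback removes the MOM ethers first by a non-protic method while the carbinol is still locked in the ketal. It sets out from 32 and returns at 33.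
- Treatment of 32 with Me3SiOTf and 2,2'-bipyridyl (CH2Cl2, 0 °C), then water, cleaves both MOM ethers through silyl ether and pyridinium-type intermediates. This should give 6-[2-hydroxy-6-(hydroxymethyl)-4-methylphenoxy]-2-methoxy-3-[(4R)-2,2,6,6-tetramethyl-1,3-dioxan-4-yl]benzoic acid F13.
- The acetonide of F13 alone is then hydrolysed with aqueous acetic acid in THF at room temperature to give 33.

**Further compounds**

F1 | step 13 | (3-{[tert-butyl(dimethyl)silyl]oxy}prop-1-yn-1-yl)lithium | [Li]C#CCO[Si](C)(C)C(C)(C)C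
F2 | step 13 | lithium 3-{[tert-butyl(dimethyl)silyl]oxy}prop-1-yn-1-olate | [Li+].[O-]C#CCO[Si](C)(C)C(C)(C)C
F3 | step 13 | tert-butyl(dimethyl)[(3-{[tri(propan-2-yl)silyl]oxy}prop-2-yn-1-yl)oxy]silane | CC(C)[Si](C(C)C)(C(C)C)OC#CCO[Si](C)(C)C(C)(C)C
F4 | step 13 | 3-triisopropylsiloxy-4-vinylcyclobutenone: 2-({[tert-butyl(dimethyl)silyl]oxy}methyl)-4-{(E)-2-[(4R)-2,2,6,6-tetramethyl-1,3-dioxan-4-yl]ethenyl}-3-{[tri(propan-2-yl)silyl]oxy}cyclobut-2-en-1-one | O=C1C(CO[Si](C)(C)C(C)(C)C)=C(O[Si](C(C)C)(C(C)C)C(C)C)C1/C=C/[C@H]3CC(C)(C)OC(C)(C)O3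
F5 | step 13 | triisopropylsiloxy dienylketene: 2-({[tert-butyl(dimethyl)silyl]oxy}methyl)-6-[(4R)-2,2,6,6-tetramethyl-1,3-dioxan-4-yl]-3-{[tri(propan-2-yl)silyl]oxy}hexa-1,3,5-trien-1-one | O=C=C(CO[Si](C)(C)C(C)(C)C)/C(O[Si](C(C)C)(C(C)C)C(C)C)=C\C=C\[C@H]1CC(C)(C)OC(C)(C)O1
F6 | step 13 | triisopropylsiloxy cyclohexadienone: 2-({[tert-butyl(dimethyl)silyl]oxy}methyl)-6-[(4R)-2,2,6,6-tetramethyl-1,3-dioxan-4-yl]-3-{[tri(propan-2-yl)silyl]oxy}cyclohexa-2,4-dien-1-one | O=C1C(CO[Si](C)(C)C(C)(C)C)=C(O[Si](C(C)C)(C(C)C)C(C)C)C=CC1[C@H]3CC(C)(C)OC(C)(C)O3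
F7 | step 13 | 2-({[tert-butyl(dimethyl)silyl]oxy}methyl)-6-[(4R)-2,2,6,6-tetramethyl-1,3-dioxan-4-yl]-3-{[tri(propan-2-yl)silyl]oxy}phenol | Oc1c([C@H]2CC(C)(C)OC(C)(C)O2)ccc(O[Si](C(C)C)(C(C)C)C(C)C)c1CO[Si](C)(C)C(C)(C)C
F8 | step 13 | tert-butyl[(2-methoxy-3-[(4R)-2,2,6,6-tetramethyl-1,3-dioxan-4-yl]-6-{[tri(propan-2-yl)silyl]oxy}phenyl)methoxy]dimethylsilane | COc1c([C@H]2CC(C)(C)OC(C)(C)O2)ccc(O[Si](C(C)C)(C(C)C)C(C)C)c1CO[Si](C)(C)C(C)(C)C
F9 | step 13 | 2-({[tert-butyl(dimethyl)silyl]oxy}methyl)-3-methoxy-4-[(4R)-2,2,6,6-tetramethyl-1,3-dioxan-4-yl]phenol | COc1c([C@H]2CC(C)(C)OC(C)(C)O2)ccc(O)c1CO[Si](C)(C)C(C)(C)C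
F10 | step 13 | 2-iodo-1-(methoxymethoxy)-3-[(methoxymethoxy)methyl]-5-methylbenzene | COCOCc1cc(C)cc(OCOC)c1I
F11 | step 11 | tert-butyl[(3,3-dibromoprop-2-en-1-yl)oxy]dimethylsilane | BrC(Br)=CCO[Si](C)(C)C(C)(C)C
F12 | step 11 | tert-butyl{[(2Z)-3-bromo-3-{2-(methoxymethoxy)-6-[(methoxymethoxy)methyl]-4-methylphenoxy}prop-2-en-1-yl]oxy}dimethylsilane | COCOCc1cc(C)cc(OCOC)c1O/C(Br)=C/CO[Si](C)(C)C(C)(C)C
F13 | step 18 | 6-[2-hydroxy-6-(hydroxymethyl)-4-methylphenoxy]-2-methoxy-3-[(4R)-2,2,6,6-tetramethyl-1,3-dioxan-4-yl]benzoic acid | COc1c([C@H]2CC(C)(C)OC(C)(C)O2)ccc(Oc2c(O)cc(C)cc2CO)c1C(=O)O
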